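The constants were chosen freely; the rest is arithmetic.

**The question.** I wanted to know which flask ends with the most monomer in chains, and how much each holds, when free monomer is also drawn off along two other paths.

all flasks: free monomer 20 mM; protic impurity 20.0 mM; initiator 0.2 mol%; time 2.5 h

| run | remark | temperature |
|---|---|---|
| epsilon | at −35 °C until 2.0 h, from then on at 25 °C |  |
| theta |  | 25 °C |
| delta |  | −35 °C |
| alpha |  | −5 °C |

    initiator → 2 initiating radical (k1 = 1.07 × 10⁻⁴ s⁻¹, Ea1 = 92.0 kJ mol⁻¹)
    2 growing radical → dead chain (k2 = 3.3 × 10⁶ M⁻¹ s⁻¹, Ea2 = 10.0 kJ mol⁻¹)
    free monomer ⇌ dormant form (K3 = 18.6, k3 = 2.60 × 10⁻⁴ s⁻¹, Ea3 = 89.0 kJ mol⁻¹, ΔH3 = −41.0 kJ mol⁻¹)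
    protic impurity + free monomer → quenched substrate (k4 = 0.00765 M⁻¹ s⁻¹, Ea4 = 54.0 kJ mol⁻¹)
    free monomer + initiating radical → growing radical + monomer in chains (k5 = 2.54 × 10⁵ M⁻¹ s⁻¹, Ea5 = 14.0 kJ mol⁻¹)
    free monomer + growing radical → monomer in chains + growing radical, rate k6*[growing radical]*[free monomer] (k6 = 3470 M⁻¹ s⁻¹, Ea6 = 38.0 kJ mol⁻¹)
    (constants at 25 °C)

- a doubled species enters its step squared and goes two at a time
- constants are those at 25 °C; use the activation energies and enthalpies for any other temperature

- the flask that comes out highest in amount of monomer in chains, in percent of the free monomer charged, or "all alike" when all lie within 1.5 percentage points (epsilon / theta / delta / alpha / all alike)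
- monomer in chains at the end, in percent of the free monomer charged, epsilon
- monomer in chains at the end, in percent of the free monomer charged, theta
- monomer in chains at the end, in percent of the free monomer charged, delta
- monomer in chains at the end, in percent of the free monomer charged, alpha

**The order.** I looked first for the concentration that sets the order of chain growth, and it is c(growing radical). Initiator gives two radicals per turn, each becoming a growing radical, and termination removes two per turn. Balancing the two makes c(growing radical) the root of the initiator constant times c(initiator) over the termination constant. In theta, 0.0400 mM of initiator gives 3.60 × 10⁻⁵ mM, so growth is pseudo-first-order in free monomer at 1.25 × 10⁻⁴ s⁻¹. Beside it stand parking as dormant form at 2.60 × 10⁻⁴ s⁻¹ and quenching at 1.53 × 10⁻⁴ s⁻¹, with protic impurity at its charge. I left out the return from dormant form, whose constant is 1.40 × 10⁻⁵ s⁻¹, as a simplification for the start, when the flask holds no dormant form. The three paths sum to λ = 5.38 × 10⁻⁴ s⁻¹. The chain share φ, growth divided by that sum, is the fraction of free monomer consumed at the start that enters chains: 23.2%.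

**Two extremes.** If free monomer stayed at its charge, theta would make 112% of the charge in 2.5 h, which is more than the charge and so impossible. If free monomer were consumed completely at these three rates, with no return from dormant form, theta would hold φ. My estimate lies under both, at φ times one minus e^(−λt), with the radical level and protic impurity held at their starting values. That gave me 23.0% for theta, just under φ.

**Cold flasks.** I did not work out numbers for the cold flasks. Growth carries an apparent activation energy of 79.0 kJ mol⁻¹, its own plus half the gap between initiation and termination, above the 54.0 kJ mol⁻¹ of quenching. So cooling lowers φ against quenching and also slows λ, and I put delta and alpha below theta. Epsilon has 0.500 h at 25 °C, less than theta's 2.5 h, so I committed to theta.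

**The forecast.** The forecast also named theta, with 23.3%, slightly above mine. It gave epsilon 13.5%, alpha 2.9% and delta 0.034%, holding that “epsilon is essentially a fresh 30-minute run at 25 °C”.

**The result.** Theta came out highest at 23.0%, with epsilon at 14.0%, alpha at 2.88% and delta at 0.0345%. Theta's lead over epsilon was gone after 25.0 h, when theta held 25.4% and epsilon 25.4%, both above φ. Epsilon reached its change of temperature with 99.5% of its free monomer, after 2.00 h. φ and λ over the remaining 0.500 h then give 14.4%, and epsilon held 14.0%.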